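## The problem

The target 23 is a Δ1(10)-octalin in which ring A (C1–C5 and C10) and ring B (C5–C10) share the C5–C10 bond (drimane-type numbering; C11 is the benzylic carbon, C1'–C6' the arene), C10 is sp2, and quaternary C9 carries a methyl group and the C11 methylene of a 2,6-dihydroxy-4-(hydroxymethyl)-3-formylphenyl group. Of its four stereocentres, C8 (CH–Me) and C9 are vicinal with their methyls cis, C5 lies across sp2 C10 with its hydrogen cis to the C9 methyl, and C3 is a remote carbinol beside the C4 gem-dimethyl carbon. A chair analysis of any ring B ketone at C10 suggests that the two C5 epimers differ little in energy and that the facial bias of C9 (methyl against arylmethyl) depends on which group is axial, so C5 needs a kinetic, intramolecular relay and C3 needs reagent control. The trisubstituted C1=C10 alkene can slip into the tetrasubstituted C5=C10 position or be captured by a flanking phenol under acid, so it has to be made by a regiospecific method. The o-(hydroxymethyl)salicylaldehyde unit tolerates neither organometallics nor oxidants, so the arene functions have to be unveiled last. The enabling feature lies in ring B: the cis C8/C9 methyls, with C11 trans to the C8 methyl, reproduce the geometry of (E)-2-methylbut-2-enal, and C10 can start as the oxygen-bearing terminus of a 1-silyloxydiene. One [4+2] then closes ring B, sets C8 and C9, and leaves a C10 oxygen cis to C11 that can later deliver C4 to C5.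

## Retrosynthesis

**Arene functions.** The MOM and silyl groups of 22 are removed last to give 23. Before that, the formyl C–C bond is cut, leading to 20. In 20 the two free arene positions are equivalent and each lies between an OMOM and the CH2OMOM group, so directed lithiation has a single outcome. Carrying the aldehyde earlier would expose it to every organometallic step. The forward reaction has to tolerate a silyl ether and the C1=C10 alkene.

**C1=C10.** The alkene of 20 is cut by ring-closing metathesis to diene 19, which comes from ketone 18 by methylenation. Dehydrating a C10 carbinol is the obvious neighbour, but it would drain into the tetrasubstituted C5=C10 isomer. Metathesis can only give the C1=C10 alkene. The forward steps must methylenate a flanked, enolisable ketone without base and close a six-membered ring at a 1,1-disubstituted alkene.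

**C2–C3.** The homoallylic carbinol of 18 (alcohol 17) is cut at C2–C3 to neopentyl aldehyde 16 and an allyl nucleophile. There is no stereocentre near C3, so the configuration is asked of the reagent (allylboration with a pinene-derived borane). A late reduction of a C3 ketone would depend on the ring A conformation. The aldehyde must react in the presence of the hindered C10 ketone.

**Redox adjustment.** Keto aldehyde 16 comes from 1,4-diol 15 by double oxidation, and 15 from cyclic acetal 13 through lactol 14. This spends two steps. In return, C5 is not next to a carbonyl until C4 is in place.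

**C4–C5.** Acetal 13 is cut at C4–C5 to bromoacetal 12, made from allylic alcohol 11. An intermolecular attack on a C10 ketone or enone (enolate alkylation, cuprate addition to an alkylidene ketone) would leave C5 to thermodynamics or to the C9 facial bias, and neither is reliable here. In 12 the tertiary C4 radical is tied to the C10 oxygen. The 5-exo closure can only give the cis-fused oxabicycle, so C4 lands on the face of the C10–O bond. That face is cis to C11, so H5 ends up cis to the C9 methyl. The same step makes quaternary C4, brings C3 in at the aldehyde oxidation level and saturates C5=C6.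

**C11–aryl.** Alcohol 11 comes from silyl ether 10. The C11–C1' bond of 10 is cut to aldehyde 4 and aryllithium 7 (from 6), with the carbinol oxygen removed by way of xanthate 9. The lithiation site between two OMOM groups is unambiguous, and 4 cannot enolise. Dissolving-metal deoxygenation would also cleave the benzylic MOM ether. Ionising conditions would create a cation beside quaternary C9. A radical deoxygenation is therefore asked for.

**Ring B (key).** Aldehyde 4 is cut at C7–C8 and C9–C10 to diene 2 and tiglic aldehyde 3. The cut removes a ring and three stereocentres and leaves two small commercial building blocks. The forward reaction needs enantiofacial control from a chiral Lewis acid, ortho regiochemistry and endo selectivity.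

**Building blocks.** Diene 2 comes from crotonaldehyde 1 by silylation. Arene 6 comes from 3,5-dihydroxybenzyl alcohol 5 by protection.

## Roads not taken

Alternative 1: Biomimetic bicyclization.

- **Cut:** C4–C5 and C9–C10, back to the acyclic (2E,6Z)-epoxyfarnesyl arene A1.
- **Forward key step:** BF3·OEt2 opens the epoxide; rings A and B close; the C8 cation relays through a 1,2-hydride shift and a C10-to-C9 methyl shift; loss of H1 gives A2.
- **Merits:** this is the shortest route by far. Both rings and all four stereocentres arise in one step from a precursor assembled by allylic coupling, and C3 comes from an enantioselective epoxidation.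
- **Weak points:**
  - A stereodefined 6Z trisubstituted alkene is required to reach the cis relationship of H5 and the migrating methyl.
  - The cascade must continue through exactly two 1,2-shifts and then stop by loss of H1. Proton loss before the shifts, a further H5 shift, and capture of the C8 or C10 cation by the electron-rich arene all compete, and nothing in A1 can be tuned to choose between them.
- **Comparison:** Alternative 1 wins clearly on step count. The chosen plan sets against that a separate, individually controllable event for each stereocentre and for the alkene position.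

Alternative 2: Late benzannulation.

- **Cut:** C3'–C4' and C5'–C6' of the arene, back to the bis-silyloxy diene A3 (already carrying the complete decalin at C11) and alkynoate A4.
- **Forward key step:** cycloaddition, loss of methanol and desilylation give benzoate A5.
- **Merits:** the arene arrives fully substituted, with the future formyl carbon in place. No aryllithium addition, no benzylic deoxygenation and no late formylation are needed. In these respects it is better than the chosen plan.
- **Weak points:**
  - It does nothing for the decalin, which holds all four stereocentres and the labile alkene and would still need its own synthesis.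
  - C11, a neopentyl carbon, would have to be bonded to the central carbon of the precursor of A3.
  - The 2-substituted diene A3 is hindered.
  - The ester of A5 must afterwards be brought to the aldehyde beside free phenols.
- **Comparison:** the chosen plan pays three steps for the arene. It buys them with a one-step arene building block and a strategy aimed at the stereochemical core.

Alternative 3: Allylsilane-terminated epoxide cyclization.

- **Cut:** C4–C5, back to epoxy allylsilane A6.
- **Forward key step:** BF3·OEt2 opens the epoxide at C4, C5 attacks anti to the C1–Si bond, and loss of silicon gives A7.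
- **Merits:** ring A, quaternary C4, the C3 carbinol and the C1=C10 alkene (fixed by the position of silicon) arise in one step. Ring A costs far fewer steps than in the chosen plan, which spends eight on it.
- **Weak points:**
  - The C5 configuration is dictated by the configuration of the silicon-bearing C1. That is a new stereocentre, remote from C8 and C9, and it must be set on a hindered alkene adjacent to quaternary C9.
  - Without control at C1, the ring B facial bias decides C5.
  - Bond formation between a tertiary cation and a trisubstituted alkene carbon next to C9 competes with semipinacol and hydride-shift collapse of the epoxide.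
  - Ring B with C8 and C9 must still be made, most likely by the cycloaddition used here.
- **Comparison:** Alternative 3 is shorter for ring A. The chosen plan sets against that a C5 relay from an oxygen that the key step creates anyway, through a ring closure with only one possible ring fusion.

Key step: step 2

Assumption: the (S)-proline-derived oxazaborolidinium is taken to leave the C2-Re face of bound tiglic aldehyde open (formyl C–H···O binding model for α-substituted enals), and the endo (formyl) mode is taken to predominate with the acyclic diene; the drawn (8R,9S,10R) adduct 4 follows from both.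

## Route

Ar = 2,6-bis(methoxymethoxy)-4-[(methoxymethoxy)methyl]phenyl.

Step 1
Reactants: 1 crotonaldehyde, (E)-but-2-enal
Product: 2 (E)-1-(tert-butyldimethylsilyloxy)buta-1,3-diene
Conditions: TBSOTf, Et3N, Et2O, 0 °C → rt
Reagents that add atoms: tert-butyldimethylsilyl triflate, CC(C)(C)[Si](C)(C)OS(=O)(=O)C(F)(F)F
Why: Soft enolisation: the silyl triflate activates the carbonyl of the s-trans enal and the amine removes a γ-proton, so O-silylation of the extended enolate gives the E dienol ether. This is a standard preparation of 1-silyloxydienes.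

Step 2
Reactants: 2 (E)-1-(tert-butyldimethylsilyloxy)buta-1,3-diene (excess); 3 tiglic aldehyde, (E)-2-methylbut-2-enal
Product: 4 (1S,2R,6R)-2-(tert-butyldimethylsilyloxy)-1,6-dimethylcyclohex-3-ene-1-carbaldehyde
Conditions: (S)-3,3-diphenyl-1-(2-methylphenyl)tetrahydro-1H,3H-pyrrolo[1,2-c][1,3,2]oxazaborole protonated with HNTf2 (20 mol%), CH2Cl2, −78 → −40 °C
Reagents that add atoms: none
Why: The aldehyde binds boron anti to its alkenyl residue with the formyl C–H held by the ring oxygen, which places the s-trans enal over one phenyl group; the s-cis diene then adds to the open face in a concerted, asynchronous [4+2] in which the C7–C8 bond (diene CH2 terminus to the enal β-carbon) runs ahead of the C9–C10 bond. The closest known reaction type is the cationic oxazaborolidine-catalysed Diels–Alder reaction of α-substituted enals such as methacrolein with simple and 1-oxygenated dienes. Ring B is closed by intermolecular cycloaddition, both bonds forming suprafacially on each partner. C8 and C9 are fixed relative to each other by the E geometry of 3 (methyls cis, formyl trans to the C8 methyl). C10 is fixed relative to C9 by the endo placement of the boron-bound formyl group under the E diene (silyloxy cis to formyl), and the absolute sense is set by the catalyst, which leaves the C2-Re face of the enal open. The regiochemistry needed is oxygen-bearing terminus to α-carbon; the silyloxy donor puts the larger HOMO coefficient on the CH2 terminus, which pairs with the β-carbon of the activated enal. The step therefore needs enantiofacial, endo and ortho selectivity: the first is the catalyst's, the other two are secured by the 1-silyloxy group and the E geometries of 2 and 3.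

Step 3
Reactants: 5 3,5-dihydroxybenzyl alcohol
Product: 6 1,3-bis(methoxymethoxy)-5-[(methoxymethoxy)methyl]benzene
Conditions: MOMCl, iPr2NEt, CH2Cl2, 0 → 40 °C
Reagents that add atoms: chloromethyl methyl ether, COCCl
Why: O-Alkylation of both phenols and the benzylic alcohol with the α-chloro ether (MOM protection). The MOM ethers later direct both lithiations and leave under acid.

Step 4
Reactants: 6 1,3-bis(methoxymethoxy)-5-[(methoxymethoxy)methyl]benzene; 4 (1S,2R,6R)-2-(tert-butyldimethylsilyloxy)-1,6-dimethylcyclohex-3-ene-1-carbaldehyde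
Product: 9 O-{(Ar)[(1R,2R,6R)-2-(tert-butyldimethylsilyloxy)-1,6-dimethylcyclohex-3-en-1-yl]methyl} S-methyl carbonodithioate (both C11 epimers), via aryllithium 7 (not isolated), via lithium alkoxide 8 (not isolated)
Conditions: 6, n-BuLi, THF, 0 °C; 4, −78 °C; CS2, −78 → 0 °C; MeI, rt
Reagents that add atoms: carbon disulfide, S=C=S; iodomethane, CI
Why: Directed ortho-metalation occurs between the two OMOM groups, and the aryllithium adds 1,2 to the non-enolisable neopentyl aldehyde. The alkoxide is trapped cold as the xanthate, which prepares the radical deoxygenation and limits silyl migration from the C10 oxygen; the C11 configuration is of no consequence.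

Step 5
Reactants: 9 xanthate of the C11 carbinol
Product: 10 tert-butyl{[(1R,5R,6S)-6-(Ar-methyl)-5,6-dimethylcyclohex-2-en-1-yl]oxy}dimethylsilane
Conditions: Bu3SnH, AIBN, toluene, 100 °C
Reagents that add atoms: none
Why: Barton–McCombie deoxygenation: the Bu3Sn radical adds to C=S, β-scission gives the doubly ortho-oxygenated benzylic C11 radical, and Bu3SnH reduces it. C9 has no hydrogen for Chugaev elimination, and the benzylic MOM ether, which dissolving metal would cleave, is untouched.

Step 6
Reactants: 10 silyl ether
Product: 11 (1R,5R,6S)-6-(Ar-methyl)-5,6-dimethylcyclohex-2-en-1-ol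
Conditions: TBAF, THF, 50 °C
Reagents that add atoms: none
Why: Fluoride-mediated cleavage of the hindered secondary silyl ether. The MOM ethers are inert to fluoride, and no base-sensitive group remains.

Step 7
Reactants: 11 (1R,5R,6S)-6-(Ar-methyl)-5,6-dimethylcyclohex-2-en-1-ol
Product: 12 2-bromo-1-ethoxy-2-methylpropyl ether of 11 (mixed bromoacetal, both acetal epimers)
Conditions: EtOCH=CMe2, Br2, CH2Cl2, −78 °C; then 11, iPr2NEt, −78 °C → rt
Reagents that add atoms: 1-ethoxy-2-methylprop-1-ene, CCOC=C(C)C; bromine, BrBr
Why: Bromine adds to the enol ether to give the α,β-dibromo ether, whose oxocarbenium ion alkylates the hindered alcohol (standard preparation of Ueno–Stork bromoacetals). The bromine is consumed before the electron-rich arene and the ring alkene are introduced, which is why N-bromosuccinimide is avoided.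

Step 8
Reactants: 12 mixed bromoacetal
Product: 13 (3aS,6R,7S,7aR)-7-(Ar-methyl)-2-ethoxy-3,3,6,7-tetramethyloctahydro-1-benzofuran (both C2 epimers)
Conditions: Bu3SnH (slow addition), AIBN, benzene, 80 °C
Reagents that add atoms: none
Why: Ueno–Stork radical cyclisation: the tertiary C4 radical closes 5-exo-trig onto C5, and the C6 radical is reduced by Bu3SnH. Only the cis-fused oxabicycle can form, so C4 bonds to C5 on the face of the C10 oxygen, which is cis to C11; H5 is thereby set cis to the C9 methyl and quaternary C4 is made in the same event.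

Step 9
Reactants: 13 bicyclic acetal
Product: 15 (1R,2S,3R,6S)-2-(Ar-methyl)-6-(1-hydroxy-2-methylpropan-2-yl)-2,3-dimethylcyclohexan-1-ol, via lactol 14 (not isolated)
Conditions: 80% aq AcOH, THF, 50 °C; evaporate; NaBH4, MeOH, 0 °C
Reagents that add atoms: water, O
Why: Mild acid hydrolyses the 2-alkoxytetrahydrofuran acetal while the MOM ethers survive, and NaBH4 reduces the open hydroxy aldehyde tautomer of the lactol. The 1,4-diol frees the C10 oxygen without C5 ever being next to a carbonyl.

Step 10
Reactants: 15 diol
Product: 16 2-[(1S,3S,4R)-3-(Ar-methyl)-3,4-dimethyl-2-oxocyclohexyl]-2-methylpropanal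
Conditions: (COCl)2, DMSO, CH2Cl2, −78 °C; Et3N, −78 → 0 °C
Reagents that add atoms: none
Why: Swern oxidation: both hydroxyls are converted into alkoxysulfonium salts before base is added, so no hydroxy aldehyde is free to close to the lactol and over-oxidise. The aldehyde has no α-hydrogen, and the cold amine quench spares the C5 centre next to the new ketone.

Step 11
Reactants: 16 keto aldehyde
Product: 17 (2S,3R,6S)-2-(Ar-methyl)-6-[(3R)-3-hydroxy-2-methylhex-5-en-2-yl]-2,3-dimethylcyclohexan-1-one
Conditions: lIpc2B(allyl) [from (−)-α-pinene], Et2O, −78 °C; NaBO3·4H2O, THF–H2O, rt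
Reagents that add atoms: B-allyldiisopinocampheylborane from (−)-α-pinene, C=CCB([C@H]1C[C@H]2C[C@@H]([C@@H]1C)C2(C)C)[C@H]1C[C@H]2C[C@@H]([C@@H]1C)C2(C)C
Why: Brown allylboration through a chair six-membered transition state; C3 is set by the reagent. The allylborane made from (+)-α-pinene is known to add to the Si face of aldehydes, so its antipode from (−)-α-pinene is used to reach the Re face and the 3R carbinol. The neopentyl aldehyde reacts far faster than the flanked ketone, and the mild NaBO3 work-up avoids base at C5.

Step 12
Reactants: 17 hydroxy ketone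
Product: 18 (2S,3R,6S)-2-(Ar-methyl)-2,3-dimethyl-6-[(3R)-2-methyl-3-(triethylsilyloxy)hex-5-en-2-yl]cyclohexan-1-one
Conditions: TESCl, imidazole, DMAP, DMF, rt
Reagents that add atoms: chlorotriethylsilane, CC[Si](Cl)(CC)CC
Why: Silylation of the secondary alcohol. Any hemiketal formed with the C10 ketone is in equilibrium with the open form and is drained through it.

Step 13
Reactants: 18 silyloxy ketone
Product: 19 triethyl{[(3R)-2-[(1R,3S,4R)-3-(Ar-methyl)-3,4-dimethyl-2-methylidenecyclohexyl]-2-methylhex-5-en-3-yl]oxy}silane
Conditions: Cp2Ti(μ-Cl)(μ-CH2)AlMe2 (Tebbe reagent), pyridine, THF–toluene, −40 °C → rt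
Reagents that add atoms: Tebbe reagent, C[Al-]1(C)C[Ti]([Cl+]1)(C2C=CC=C2)C3C=CC=C3
Why: Tebbe methylenation: the methylidene Cp2Ti=CH2 released from the reagent undergoes [2+2] addition to the ketone and cycloreversion to the alkene. The reagent is non-basic and small, which suits a flanked ketone with an epimerisable α-centre where a phosphorus ylide would not.

Step 14
Reactants: 19 diene
Product: 20 triethylsilyl ether of (2R,5S,6R,8aR)-5-(Ar-methyl)-1,1,5,6-tetramethyl-1,2,3,5,6,7,8,8a-octahydronaphthalen-2-ol (drimane numbering 3R,5R,8R,9S)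
Conditions: (H2IMes)(PCy3)Cl2Ru=CHPh (second-generation Grubbs catalyst, 5 mol%), toluene, 80 °C
Reagents that add atoms: none
Why: Ring-closing metathesis of the terminal alkene with the 1,1-disubstituted alkene closes ring A with loss of ethene. The double bond can only be C1=C10, so the tetrasubstituted isomer is excluded by construction.

Step 15
Reactants: 20 octalin silyl ether
Product: 22 2,4-bis(methoxymethoxy)-6-[(methoxymethoxy)methyl]-3-{[(1S,2R,4aR,6R)-1,2,5,5-tetramethyl-6-(triethylsilyloxy)-1,2,3,4,4a,5,6,7-octahydronaphthalen-1-yl]methyl}benzaldehyde, via aryllithium 21 (not isolated)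
Conditions: s-BuLi, TMEDA, THF, −78 °C; DMF, −78 → 0 °C; aq NH4Cl
Reagents that add atoms: N,N-dimethylformamide, CN(C)C=O
Why: Directed ortho-metalation at the position flanked by an OMOM and the CH2OMOM group, followed by formylation with DMF. The two candidate positions are equivalent, so a single aldehyde results.

Step 16
Reactants: 22 protected aldehyde
Product: 23 2,4-dihydroxy-6-(hydroxymethyl)-3-{[(1S,2R,4aR,6R)-6-hydroxy-1,2,5,5-tetramethyl-1,2,3,4,4a,5,6,7-octahydronaphthalen-1-yl]methyl}benzaldehyde (target)
Conditions: 3 M aq HCl, THF, 45 °C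
Reagents that add atoms: none
Why: Acid hydrolysis of the three formaldehyde acetals (MOM ethers) and of the triethylsilyl ether. The MOM group ortho to the formyl group leaves first and the benzylic one last; water rather than an alcohol as co-solvent avoids acetalisation of the aldehyde.

## Compound list

1 | crotonaldehyde, (E)-but-2-enal | C/C=C/C=O | starting material
2 | (E)-1-(tert-butyldimethylsilyloxy)buta-1,3-diene | C=C/C=C/O[Si](C)(C)C(C)(C)C | intermediate
3 | tiglic aldehyde, (E)-2-methylbut-2-enal | C/C=C(\C)C=O | starting material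
4 | (1S,2R,6R)-2-(tert-butyldimethylsilyloxy)-1,6-dimethylcyclohex-3-ene-1-carbaldehyde | C[C@@H]1CC=C[C@@H](O[Si](C)(C)C(C)(C)C)[C@@]1(C)C=O | intermediate
5 | 3,5-dihydroxybenzyl alcohol | OCc1cc(O)cc(O)c1 | starting material
6 | 1,3-bis(methoxymethoxy)-5-[(methoxymethoxy)methyl]benzene | COCOCc1cc(OCOC)cc(OCOC)c1 | intermediate
7 | {2,6-bis(methoxymethoxy)-4-[(methoxymethoxy)methyl]phenyl}lithium | [Li]c1c(OCOC)cc(COCOC)cc1OCOC | intermediate (not isolated)
8 | lithium (Ar)[(1R,2R,6R)-2-(tert-butyldimethylsilyloxy)-1,6-dimethylcyclohex-3-en-1-yl]methanolate, C11 epimers | C[C@@H]1CC=C[C@@H](O[Si](C)(C)C(C)(C)C)[C@@]1(C)C([O-])c1c(OCOC)cc(COCOC)cc1OCOC.[Li+] | intermediate (not isolated)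
9 | O-{(Ar)[(1R,2R,6R)-2-(tert-butyldimethylsilyloxy)-1,6-dimethylcyclohex-3-en-1-yl]methyl} S-methyl carbonodithioate, C11 epimers | C[C@@H]1CC=C[C@@H](O[Si](C)(C)C(C)(C)C)[C@@]1(C)C(OC(=S)SC)c1c(OCOC)cc(COCOC)cc1OCOC | intermediate
10 | tert-butyl{[(1R,5R,6S)-6-(Ar-methyl)-5,6-dimethylcyclohex-2-en-1-yl]oxy}dimethylsilane | C[C@@H]1CC=C[C@@H](O[Si](C)(C)C(C)(C)C)[C@@]1(C)Cc1c(OCOC)cc(COCOC)cc1OCOC | intermediate
11 | (1R,5R,6S)-6-(Ar-methyl)-5,6-dimethylcyclohex-2-en-1-ol | C[C@@H]1CC=C[C@@H](O)[C@@]1(C)Cc1c(OCOC)cc(COCOC)cc1OCOC | intermediate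
12 | 2-bromo-1-ethoxy-2-methylpropyl ether of 11, acetal epimers | C[C@@H]1CC=C[C@@H](OC(OCC)C(C)(C)Br)[C@@]1(C)Cc1c(OCOC)cc(COCOC)cc1OCOC | intermediate
13 | (3aS,6R,7S,7aR)-7-(Ar-methyl)-2-ethoxy-3,3,6,7-tetramethyloctahydro-1-benzofuran, C2 epimers | C[C@@H]1CC[C@@H]2[C@@H](OC(OCC)C2(C)C)[C@@]1(C)Cc1c(OCOC)cc(COCOC)cc1OCOC | intermediate
14 | (3aS,6R,7S,7aR)-7-(Ar-methyl)-3,3,6,7-tetramethyloctahydro-1-benzofuran-2-ol, C2 epimers | C[C@@H]1CC[C@@H]2[C@@H](OC(O)C2(C)C)[C@@]1(C)Cc1c(OCOC)cc(COCOC)cc1OCOC | intermediate (not isolated)
15 | (1R,2S,3R,6S)-2-(Ar-methyl)-6-(1-hydroxy-2-methylpropan-2-yl)-2,3-dimethylcyclohexan-1-ol | C[C@@H]1CC[C@@H](C(C)(C)CO)[C@@H](O)[C@@]1(C)Cc1c(OCOC)cc(COCOC)cc1OCOC | intermediate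
16 | 2-[(1S,3S,4R)-3-(Ar-methyl)-3,4-dimethyl-2-oxocyclohexyl]-2-methylpropanal | C[C@@H]1CC[C@@H](C(C)(C)C=O)C(=O)[C@@]1(C)Cc1c(OCOC)cc(COCOC)cc1OCOC | intermediate
17 | (2S,3R,6S)-2-(Ar-methyl)-6-[(3R)-3-hydroxy-2-methylhex-5-en-2-yl]-2,3-dimethylcyclohexan-1-one | C[C@@H]1CC[C@@H](C(C)(C)[C@H](O)CC=C)C(=O)[C@@]1(C)Cc1c(OCOC)cc(COCOC)cc1OCOC | intermediate
18 | (2S,3R,6S)-2-(Ar-methyl)-2,3-dimethyl-6-[(3R)-2-methyl-3-(triethylsilyloxy)hex-5-en-2-yl]cyclohexan-1-one | C[C@@H]1CC[C@@H](C(C)(C)[C@H](O[Si](CC)(CC)CC)CC=C)C(=O)[C@@]1(C)Cc1c(OCOC)cc(COCOC)cc1OCOC | intermediate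
19 | triethyl{[(3R)-2-[(1R,3S,4R)-3-(Ar-methyl)-3,4-dimethyl-2-methylidenecyclohexyl]-2-methylhex-5-en-3-yl]oxy}silane | C[C@@H]1CC[C@@H](C(C)(C)[C@H](O[Si](CC)(CC)CC)CC=C)C(=C)[C@@]1(C)Cc1c(OCOC)cc(COCOC)cc1OCOC | intermediate
20 | triethylsilyl ether of (2R,5S,6R,8aR)-5-(Ar-methyl)-1,1,5,6-tetramethyl-1,2,3,5,6,7,8,8a-octahydronaphthalen-2-ol | C[C@@H]1CC[C@@H]2C(=CC[C@@H](O[Si](CC)(CC)CC)C2(C)C)[C@@]1(C)Cc1c(OCOC)cc(COCOC)cc1OCOC | intermediate
21 | aryllithium from 20, lithium at the arene carbon between an OMOM and the CH2OMOM group | C[C@@H]1CC[C@@H]2C(=CC[C@@H](O[Si](CC)(CC)CC)C2(C)C)[C@@]1(C)Cc1c(OCOC)cc(COCOC)c([Li])c1OCOC | intermediate (not isolated)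
22 | 2,4-bis(methoxymethoxy)-6-[(methoxymethoxy)methyl]-3-{[(1S,2R,4aR,6R)-1,2,5,5-tetramethyl-6-(triethylsilyloxy)-1,2,3,4,4a,5,6,7-octahydronaphthalen-1-yl]methyl}benzaldehyde | C[C@@H]1CC[C@@H]2C(=CC[C@@H](O[Si](CC)(CC)CC)C2(C)C)[C@@]1(C)Cc1c(OCOC)cc(COCOC)c(C=O)c1OCOC | intermediate
23 | 2,4-dihydroxy-6-(hydroxymethyl)-3-{[(1S,2R,4aR,6R)-6-hydroxy-1,2,5,5-tetramethyl-1,2,3,4,4a,5,6,7-octahydronaphthalen-1-yl]methyl}benzaldehyde | C[C@@H]1CC[C@@H]2C(=CC[C@@H](O)C2(C)C)[C@@]1(C)Cc1c(O)cc(CO)c(C=O)c1O | target

## Step count and least certain steps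

Total: 16 steps. Longest linear sequence: 15 steps (steps 1, 2 and 4–16, from crotonaldehyde); step 3 is the one-step arene branch.

**Step 2 (key step).** What may go wrong: the strongly Lewis-acidic catalyst may divert the silyl dienol ether into carbonyl addition or silyl transfer faster than the sluggish α,β-disubstituted enal undergoes cycloaddition. Enantiofacial or endo selectivity may also be incomplete, and endo selectivity matters here because the C10 configuration later relays to C5. Fallback: 2 and 3 are combined under Me2AlCl to give the racemic endo adduct, which is 4 together with its enantiomer (1R,2S,6S)-2-(tert-butyldimethylsilyloxy)-1,6-dimethylcyclohex-3-ene-1-carbaldehyde F1. The enantiomers are separated by preparative chromatography on a chiral stationary phase, and the route is rejoined at 4. If exo addition prevails instead, the fallback given under step 8 does not use the C10 configuration.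

**Step 8 (radical cyclisation).** What may go wrong: hydrogen transfer to the tertiary radical before ring closure, or slow formation of the congested C4–C5 bond beside the arylmethyl-bearing quaternary centre. Fallback, setting out from 11: Dess–Martin oxidation gives (5R,6S)-6-(Ar-methyl)-5,6-dimethylcyclohex-2-en-1-one F2. Conjugate reduction with K[s-Bu3BH] and trapping of the enolate with acetone (ZnCl2) gives (2S,3R)-2-(Ar-methyl)-6-(2-hydroxypropan-2-yl)-2,3-dimethylcyclohexan-1-one F3. Dehydration (Burgess reagent, then DBU) gives (2S,3R)-2-(Ar-methyl)-2,3-dimethyl-6-(propan-2-ylidene)cyclohexan-1-one F4. Conjugate addition of vinylMgBr with CuI and TMSCl gives trimethyl{[(5R,6S)-6-(Ar-methyl)-5,6-dimethyl-2-(2-methylbut-3-en-2-yl)cyclohex-1-en-1-yl]oxy}silane F5, and mild aqueous acid hydrolyses it to (2S,3R,6S)-2-(Ar-methyl)-2,3-dimethyl-6-(2-methylbut-3-en-2-yl)cyclohexan-1-one F6. OsO4/NaIO4 cleavage of the vinyl group then comes back to the route at 16. The cost is that C5 then rests on protonation and equilibration, so its epimers would have to be separated.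

**Step 10 (double Swern oxidation).** What may go wrong: incomplete activation of the very hindered C10 hydroxyl lets the intermediate hydroxy aldehyde close to the lactol, which is then over-oxidised. The amine may also epimerise C5 once the ketone is present. Fallback, setting out from lactol 14 (step 9 stopped after the hydrolysis): Wittig methylenation (Ph3P=CH2) opens the lactol to (1R,2S,3R,6S)-2-(Ar-methyl)-2,3-dimethyl-6-(2-methylbut-3-en-2-yl)cyclohexan-1-ol F7. Dess–Martin oxidation gives the vinyl ketone F6, and OsO4/NaIO4 cleavage comes back to the route at 16. In this sequence no free hydroxy aldehyde exists at any stage.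

**Step 13 (Tebbe methylenation, with the metathesis of step 14).** What may go wrong: enolisation of the flanked ketone by the Tebbe reagent instead of methylenation, which returns or epimerises the ketone. Ring closure at the hindered 1,1-disubstituted alkene may also be slow. Fallback, setting out from 18: OsO4/NaIO4 cleavage of the terminal alkene gives (3R)-4-[(1S,3S,4R)-3-(Ar-methyl)-3,4-dimethyl-2-oxocyclohexyl]-4-methyl-3-(triethylsilyloxy)pentanal F8. Intramolecular McMurry coupling with TiCl3(DME)1.5 and Zn–Cu couple in refluxing DME joins C1 and C10 directly and comes back to the route at 20.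

**Step 16 (global deprotection).** What may go wrong: while the slow benzylic MOM ether is forced off, the hydroxymethyl and formyl groups may acetalise, and a freed phenol may add across the C1=C10 alkene under acid. Fallback, setting out from 20: the protecting groups are removed before any aldehyde is present (dilute aq HCl in THF–MeOH; with no formyl group there is nothing to acetalise and the acid can be kept weaker). This gives 2-{[(1S,2R,4aR,6R)-6-hydroxy-1,2,5,5-tetramethyl-1,2,3,4,4a,5,6,7-octahydronaphthalen-1-yl]methyl}-5-(hydroxymethyl)benzene-1,3-diol F9. The formyl group is then introduced ortho to a phenol by magnesium-mediated formylation (MgCl2, Et3N, paraformaldehyde, MeCN, reflux), which arrives at 23 directly. This fallback also replaces the lithiation of step 15.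

## Further compounds

F1 | step 2 | (1R,2S,6S)-2-(tert-butyldimethylsilyloxy)-1,6-dimethylcyclohex-3-ene-1-carbaldehyde (enantiomer of 4) | C[C@H]1CC=C[C@H](O[Si](C)(C)C(C)(C)C)[C@]1(C)C=O
F2 | step 8 | (5R,6S)-6-(Ar-methyl)-5,6-dimethylcyclohex-2-en-1-one | C[C@@H]1CC=CC(=O)[C@@]1(C)Cc1c(OCOC)cc(COCOC)cc1OCOC
F3 | step 8 | (2S,3R)-2-(Ar-methyl)-6-(2-hydroxypropan-2-yl)-2,3-dimethylcyclohexan-1-one, C6 epimers | C[C@@H]1CCC(C(C)(C)O)C(=O)[C@@]1(C)Cc1c(OCOC)cc(COCOC)cc1OCOC
F4 | step 8 | (2S,3R)-2-(Ar-methyl)-2,3-dimethyl-6-(propan-2-ylidene)cyclohexan-1-one | C[C@@H]1CCC(=C(C)C)C(=O)[C@@]1(C)Cc1c(OCOC)cc(COCOC)cc1OCOC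
F5 | step 8 | trimethyl{[(5R,6S)-6-(Ar-methyl)-5,6-dimethyl-2-(2-methylbut-3-en-2-yl)cyclohex-1-en-1-yl]oxy}silane | C[C@@H]1CCC(C(C)(C)C=C)=C(O[Si](C)(C)C)[C@@]1(C)Cc1c(OCOC)cc(COCOC)cc1OCOC
F6 | step 8 | (2S,3R,6S)-2-(Ar-methyl)-2,3-dimethyl-6-(2-methylbut-3-en-2-yl)cyclohexan-1-one | C[C@@H]1CC[C@@H](C(C)(C)C=C)C(=O)[C@@]1(C)Cc1c(OCOC)cc(COCOC)cc1OCOC
F7 | step 10 | (1R,2S,3R,6S)-2-(Ar-methyl)-2,3-dimethyl-6-(2-methylbut-3-en-2-yl)cyclohexan-1-ol | C[C@@H]1CC[C@@H](C(C)(C)C=C)[C@@H](O)[C@@]1(C)Cc1c(OCOC)cc(COCOC)cc1OCOC
F8 | step 13 | (3R)-4-[(1S,3S,4R)-3-(Ar-methyl)-3,4-dimethyl-2-oxocyclohexyl]-4-methyl-3-(triethylsilyloxy)pentanal | C[C@@H]1CC[C@@H](C(C)(C)[C@H](O[Si](CC)(CC)CC)CC=O)C(=O)[C@@]1(C)Cc1c(OCOC)cc(COCOC)cc1OCOC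
F9 | step 16 | 2-{[(1S,2R,4aR,6R)-6-hydroxy-1,2,5,5-tetramethyl-1,2,3,4,4a,5,6,7-octahydronaphthalen-1-yl]methyl}-5-(hydroxymethyl)benzene-1,3-diol | C[C@@H]1CC[C@@H]2C(=CC[C@@H](O)C2(C)C)[C@@]1(C)Cc1c(O)cc(CO)cc1O
A1 | alternative 1 | methyl 4-{(2E,6Z)-9-[(2R)-3,3-dimethyloxiran-2-yl]-3,7-dimethylnona-2,6-dien-1-yl}-3,5-dimethoxybenzoate | COC(=O)c1cc(OC)c(C/C=C(\C)CC/C=C(/C)CC[C@H]2OC2(C)C)c(OC)c1
A2 | alternative 1 | methyl 4-{[(1S,2R,4aR,6R)-6-hydroxy-1,2,5,5-tetramethyl-1,2,3,4,4a,5,6,7-octahydronaphthalen-1-yl]methyl}-3,5-dimethoxybenzoate | C[C@@H]1CC[C@@H]2C(=CC[C@@H](O)C2(C)C)[C@@]1(C)Cc1c(OC)cc(C(=O)OC)cc1OC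
A3 | alternative 2 | 1-methoxy-1,3-bis(trimethylsilyloxy)buta-1,3-diene carrying at C2 the {(1S,2R,4aR,6R)-6-(tert-butyldimethylsilyloxy)-1,2,5,5-tetramethyl-1,2,3,4,4a,5,6,7-octahydronaphthalen-1-yl}methyl group | C[C@@H]1CC[C@@H]2C(=CC[C@@H](O[Si](C)(C)C(C)(C)C)C2(C)C)[C@@]1(C)CC(C(=C)O[Si](C)(C)C)=C(OC)O[Si](C)(C)C
A4 | alternative 2 | methyl 4-(tert-butyldimethylsilyloxy)but-2-ynoate | COC(=O)C#CCO[Si](C)(C)C(C)(C)C
A5 | alternative 2 | methyl 2,4-dihydroxy-6-[(tert-butyldimethylsilyloxy)methyl]-3-{[(1S,2R,4aR,6R)-6-(tert-butyldimethylsilyloxy)-1,2,5,5-tetramethyl-1,2,3,4,4a,5,6,7-octahydronaphthalen-1-yl]methyl}benzoate | C[C@@H]1CC[C@@H]2C(=CC[C@@H](O[Si](C)(C)C(C)(C)C)C2(C)C)[C@@]1(C)Cc1c(O)cc(CO[Si](C)(C)C(C)(C)C)c(C(=O)OC)c1O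
A6 | alternative 3 | epoxy allylsilane: ring B cyclohexene (C5=C10) with the C8 and C9 methyls cis, the 2,6-dimethoxy-4-[(tert-butyldimethylsilyloxy)methyl]benzyl group on C9, and on C10 a 1-(trimethylsilyl)-3-[(2R)-3,3-dimethyloxiran-2-yl]propyl chain | C[C@@H]1CCC=C([C@@H]([Si](C)(C)C)CC[C@H]2OC2(C)C)[C@@]1(C)Cc1c(OC)cc(CO[Si](C)(C)C(C)(C)C)cc1OC
A7 | alternative 3 | (2R,5S,6R,8aR)-5-{2,6-dimethoxy-4-[(tert-butyldimethylsilyloxy)methyl]benzyl}-1,1,5,6-tetramethyl-1,2,3,5,6,7,8,8a-octahydronaphthalen-2-ol | C[C@@H]1CC[C@@H]2C(=CC[C@@H](O)C2(C)C)[C@@]1(C)Cc1c(OC)cc(CO[Si](C)(C)C(C)(C)C)cc1OC
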